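**Retrosynthetic overview**

- The 2-substituted acrolein is made last by α-methylenation of a C7 acetaldehyde side chain, which comes from oxidative cleavage of a C7 allyl group.
- The C4–O ester bond is cut to a silyl dienol ether of the 7-allyl enone plus (2E,4R)-2,4-dimethyloct-2-enoic acid. They are joined by a new λ3-iodane-mediated γ-acyloxylation that sets C4 (the convergent key step).
- The C7 allyl group comes from kinetic enolate allylation. The C1 carboxyl comes from enol triflate alkoxycarbonylation and CuH conjugate reduction at the saturated ketone of dithiolane-protected Wieland–Miescher ketone.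
- Ring order: ring B (the cyclohexane that will carry the carboxyl and acyloxy groups) and ring A (the cyclohexenone) are bought already fused in (S)-Wieland–Miescher ketone, so no ring is formed in the route. Its quaternary centre controls every new ring stereocentre.
- The side-chain acid comes from Evans methylation of an N-hexanoyl oxazolidinone, reduction, one-pot oxidation/Wittig olefination and saponification.

Assumption: the three purchased building blocks and all named reagents are taken as commercially available; ring positions use naphthalene numbering (C1 carboxyl-bearing, C4 acyloxy-bearing, C4a=C5 enone alkene, C6 ketone, C7 side-chain carbon, C8a methyl-bearing) and β means the face of the C8a methyl group.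

**Route**

Step 1
Reactants: 1 (S)-Wieland–Miescher ketone [(8aS)-8a-methyl-3,4,8,8a-tetrahydronaphthalene-1,6(2H,7H)-dione]
Product: 2 (8aS)-6,6-(ethylenedithio)-8a-methyl-3,4,6,7,8,8a-hexahydronaphthalen-1(2H)-one
Conditions: HS(CH2)2SH (1.05 equiv), TsOH·H2O (10 mol%), AcOH, rt
Reagents that add atoms: ethane-1,2-dithiol SCCS
Why: Acid-catalysed thioketalisation in AcOH is selective for the conjugated C6 carbonyl of the enedione, keeps the C4a=C5 alkene in place and leaves the hindered C1 ketone free.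

Step 2
Reactants: 2 (8aS)-6,6-(ethylenedithio)-8a-methyl-3,4,6,7,8,8a-hexahydronaphthalen-1(2H)-one
Product: 4 (8aS)-6,6-(ethylenedithio)-8a-methyl-3,4,6,7,8,8a-hexahydronaphthalen-1-yl trifluoromethanesulfonate, via potassium enolate 3 (not isolated)
Conditions: KN(SiMe3)2 (1.1 equiv), THF, −78 °C; then PhNTf2 (1.15 equiv), −78 → 0 °C
Reagents that add atoms: N-phenylbis(trifluoromethanesulfonimide) O=S(=O)(N(c1ccccc1)S(=O)(=O)C(F)(F)F)C(F)(F)F
Why: The C1 ketone can enolise only towards C2 because C8a is quaternary, so enol triflate formation from the potassium enolate gives a single regioisomer.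

Step 3
Reactants: 4 (8aS)-6,6-(ethylenedithio)-8a-methyl-3,4,6,7,8,8a-hexahydronaphthalen-1-yl trifluoromethanesulfonate
Product: 5 4-methoxybenzyl (8aS)-6,6-(ethylenedithio)-8a-methyl-3,4,6,7,8,8a-hexahydronaphthalene-1-carboxylate
Conditions: Pd(OAc)2 (5 mol%), PPh3 (10 mol%), CO (1 atm), 4-MeOC6H4CH2OH (4 equiv), Et3N (2 equiv), DMF, 60 °C
Reagents that add atoms: carbon monoxide [C-]#[O+]; 4-methoxybenzyl alcohol COc1ccc(CO)cc1
Why: Palladium-catalysed alkoxycarbonylation of an enol triflate (oxidative addition to zerovalent palladium, CO insertion, alcoholysis) installs the carboxyl carbon directly as an acid-labile ester.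

Step 4
Reactants: 5 4-methoxybenzyl (8aS)-6,6-(ethylenedithio)-8a-methyl-3,4,6,7,8,8a-hexahydronaphthalene-1-carboxylate
Product: 6 4-methoxybenzyl (1S,8aR)-6,6-(ethylenedithio)-8a-methyl-1,2,3,4,6,7,8,8a-octahydronaphthalene-1-carboxylate
Conditions: Cu(OAc)2·H2O (5 mol%), 1,2-C6H4(PPh2)2 (5 mol%), (EtO)2MeSiH (2 equiv), t-BuOH (2 equiv), PhMe, rt
Reagents that add atoms: none
Why: CuH-catalysed conjugate reduction delivers hydride to the unhindered C2 and the enolate is protonated at C1 from the α face, anti to the axial C8a methyl group, giving the equatorial ester cis to the methyl group (1S), which is also the thermodynamic epimer.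

Step 5
Reactants: 6 4-methoxybenzyl (1S,8aR)-6,6-(ethylenedithio)-8a-methyl-1,2,3,4,6,7,8,8a-octahydronaphthalene-1-carboxylate
Product: 7 4-methoxybenzyl (1S,8aR)-8a-methyl-6-oxo-1,2,3,4,6,7,8,8a-octahydronaphthalene-1-carboxylate
Conditions: MeI (10 equiv), CaCO3 (3 equiv), MeCN/H2O (4:1), 55 °C
Reagents that add atoms: water O
Why: Alkylative dethioketalisation (S-methylation, then hydrolysis of the allylic sulfonium) releases the enone under near-neutral conditions that leave the ester and the C1 centre untouched.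

Step 6
Reactants: 7 4-methoxybenzyl (1S,8aR)-8a-methyl-6-oxo-1,2,3,4,6,7,8,8a-octahydronaphthalene-1-carboxylate
Product: 9 4-methoxybenzyl (1S,7R,8aR)-7-allyl-8a-methyl-6-oxo-1,2,3,4,6,7,8,8a-octahydronaphthalene-1-carboxylate, via lithium dienolate 8 (not isolated)
Conditions: LiN(iPr)2 (1.1 equiv), THF, −78 °C; then allyl bromide (1.5 equiv), DMPU, −78 → −30 °C
Reagents that add atoms: allyl bromide C=CCBr
Why: Kinetic deprotonation at the α' carbon C7 gives the cross-conjugated dienolate, and enolate alkylation occurs on the α face, anti to the pseudoaxial C8a methyl group, giving the equatorial 7-allyl group (7R), also the more stable epimer.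

Step 7
Reactants: 9 4-methoxybenzyl (1S,7R,8aR)-7-allyl-8a-methyl-6-oxo-1,2,3,4,6,7,8,8a-octahydronaphthalene-1-carboxylate
Product: 10 4-methoxybenzyl (1S,7R,8aR)-7-allyl-6-(tert-butyldimethylsilyloxy)-8a-methyl-1,2,3,7,8,8a-hexahydronaphthalene-1-carboxylate
Conditions: TBSOTf (1.3 equiv), Et3N (3 equiv), CH2Cl2, 0 °C
Reagents that add atoms: tert-butyldimethylsilyl trifluoromethanesulfonate CC(C)(C)[Si](C)(C)OS(=O)(=O)C(F)(F)F
Why: Soft enolisation (O-silylation, then removal of a γ-hydrogen at C4 by the amine) gives the thermodynamic linear silyl dienol ether C6(OSi)=C5–C4a=C4 needed for γ-functionalisation.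

Step 8
Reactants: 11 (R)-4-benzyloxazolidin-2-one; 12 hexanoyl chloride
Product: 13 (R)-4-benzyl-3-hexanoyloxazolidin-2-one
Conditions: Et3N (1.5 equiv), DMAP (10 mol%), CH2Cl2, 0 °C → rt
Reagents that add atoms: none
Why: DMAP-catalysed N-acylation of the oxazolidinone by the acid chloride is a standard way to load the Evans auxiliary.

Step 9
Reactants: 13 (R)-4-benzyl-3-hexanoyloxazolidin-2-one
Product: 15 (R)-4-benzyl-3-[(R)-2-methylhexanoyl]oxazolidin-2-one, via sodium (Z)-enolate 14 (not isolated)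
Conditions: NaN(SiMe3)2 (1.1 equiv), THF, −78 °C; then MeI (5 equiv), −78 °C
Reagents that add atoms: iodomethane CI
Why: Evans asymmetric alkylation: the chelated (Z)-enolate is methylated on the face opposite the benzyl group, which with the (R)-auxiliary gives the (R)-2-methyl centre.

Step 10
Reactants: 15 (R)-4-benzyl-3-[(R)-2-methylhexanoyl]oxazolidin-2-one
Product: 16 (R)-2-methylhexan-1-ol
Conditions: LiBH4 (1.2 equiv), H2O (1 equiv), Et2O, 0 °C → rt
Reagents that add atoms: none
Why: Reductive cleavage of the imide by LiBH4 releases the primary alcohol without touching the α-stereocentre and returns the auxiliary.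

Step 11
Reactants: 16 (R)-2-methylhexan-1-ol
Product: 18 ethyl (2E,4R)-2,4-dimethyloct-2-enoate, via (R)-2-methylhexanal 17 (not isolated)
Conditions: TEMPO (10 mol%), PhI(OAc)2 (1.1 equiv), CH2Cl2, rt; then Ph3P=C(Me)CO2Et (1.5 equiv), rt
Reagents that add atoms: ethyl 2-(triphenylphosphoranylidene)propanoate CCOC(=O)C(C)=P(c1ccccc1)(c1ccccc1)c1ccccc1
Why: Mild nitroxyl oxidation gives the configurationally labile aldehyde, which is trapped in the same pot by a stabilised ylide (Wittig olefination) with high E selectivity and no epimerisation.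

Step 12
Reactants: 18 ethyl (2E,4R)-2,4-dimethyloct-2-enoate
Product: 20 (2E,4R)-2,4-dimethyloct-2-enoic acid, via lithium carboxylate 19 (not isolated)
Conditions: LiOH·H2O (3 equiv), THF/H2O (3:1), 40 °C; then 1 M HCl
Reagents that add atoms: lithium hydroxide [Li+].[OH-]
Why: Saponification of the conjugated ester with LiOH is mild enough to keep the alkene geometry and the γ-stereocentre.

Step 13
Reactants: 10 4-methoxybenzyl (1S,7R,8aR)-7-allyl-6-(tert-butyldimethylsilyloxy)-8a-methyl-1,2,3,7,8,8a-hexahydronaphthalene-1-carboxylate; 20 (2E,4R)-2,4-dimethyloct-2-enoic acid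
Product: 22 4-methoxybenzyl (1S,4R,7R,8aR)-7-allyl-4-[(2E,4R)-2,4-dimethyloct-2-enoyloxy]-8a-methyl-6-oxo-1,2,3,4,6,7,8,8a-octahydronaphthalene-1-carboxylate, via bis(acyloxy)-λ3-iodane 21 (not isolated)
Conditions: PhIO (1.2 equiv), 20 (2.5 equiv), 4 Å MS, CH2Cl2, rt, 1 h; then 10, Me3SiOTf (10 mol%), −78 → −40 °C
Reagents that add atoms: none
Why: Proposed new method: vinylogous (γ-selective) oxidative acyloxylation of a silyl dienol ether by a bis(acyloxy)aryl-λ3-iodane built from the side-chain acid itself - silyl triflate ionises one carboxylate from trivalent iodine, the dienol ether oxygen binds the iodine centre to give an O-bound dienolonium species, and carboxylate then adds to the remote diene terminus C4 in an SN2''-type displacement that expels PhI and re-forms the conjugated C4a=C5–C6=O enone (γ attack should beat α attack at C5 because only it gives the conjugated enone directly), entering axially on the β face so that ring B stays a chair in continuous overlap with the π system (the stereoelectronic preference that sends oxidants to the 6β position of steroidal 3,5-dienol ethers), which sets 4R; the closest known reaction types are the α-acyloxylation of silyl enol ethers and ketones with PhI(OAc)2-type reagents and the para-selective oxidative dearomatisation of phenols with PhI(OAc)2, where acetate adds to the vinylogous position of an O-bound aryl-λ3-iodane.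

Step 14
Reactants: 22 4-methoxybenzyl (1S,4R,7R,8aR)-7-allyl-4-[(2E,4R)-2,4-dimethyloct-2-enoyloxy]-8a-methyl-6-oxo-1,2,3,4,6,7,8,8a-octahydronaphthalene-1-carboxylate
Product: 23 (1S,4R,7R,8aR)-7-allyl-4-[(2E,4R)-2,4-dimethyloct-2-enoyloxy]-8a-methyl-6-oxo-1,2,3,4,6,7,8,8a-octahydronaphthalene-1-carboxylic acid
Conditions: CF3CO2H (20 vol%), anisole (5 equiv), CH2Cl2, 0 °C
Reagents that add atoms: none
Why: Acidolysis of the 4-methoxybenzyl ester (ionisation to the benzylic cation, trapped by anisole in a Friedel–Crafts alkylation) frees the acid while the conjugated ester, enone and terminal alkene are inert to brief cold acid.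

Step 15
Reactants: 23 (1S,4R,7R,8aR)-7-allyl-4-[(2E,4R)-2,4-dimethyloct-2-enoyloxy]-8a-methyl-6-oxo-1,2,3,4,6,7,8,8a-octahydronaphthalene-1-carboxylic acid
Product: 25 (1S,4R,7S,8aR)-4-[(2E,4R)-2,4-dimethyloct-2-enoyloxy]-8a-methyl-6-oxo-7-(2-oxoethyl)-1,2,3,4,6,7,8,8a-octahydronaphthalene-1-carboxylic acid, via vicinal diol 24 (not isolated)
Conditions: OsO4 (2 mol%), NaIO4 (4 equiv), 2,6-lutidine (3 equiv), dioxane/H2O (3:1), rt
Reagents that add atoms: osmium tetroxide O=[Os](=O)(=O)=O; sodium periodate [Na+].[O-]I(=O)(=O)=O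
Why: Lemieux–Johnson oxidation: OsO4 dihydroxylates the electron-rich monosubstituted alkene much faster than the two electron-poor trisubstituted conjugated alkenes, and periodate cleaves the diol to the aldehyde.

Step 16
Reactants: 25 (1S,4R,7S,8aR)-4-[(2E,4R)-2,4-dimethyloct-2-enoyloxy]-8a-methyl-6-oxo-7-(2-oxoethyl)-1,2,3,4,6,7,8,8a-octahydronaphthalene-1-carboxylic acid
Product: 26 (1S,4R,7S,8aR)-4-[(2E,4R)-2,4-dimethyloct-2-enoyloxy]-8a-methyl-6-oxo-7-(3-oxoprop-1-en-2-yl)-1,2,3,4,6,7,8,8a-octahydronaphthalene-1-carboxylic acid (target)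
Conditions: 37% aq. CH2O (1.5 equiv), pyrrolidine (20 mol%), EtCO2H (20 mol%), i-PrOH, 45 °C
Reagents that add atoms: formaldehyde C=O
Why: Amine-catalysed α-methylenation of the aldehyde (enamine Mannich condensation with formaldehyde, then loss of the amine) turns CH2–CHO into C(=CH2)–CHO, and C7 keeps its equatorial, thermodynamically preferred configuration.

**Compound list**

1 | (S)-Wieland–Miescher ketone [(8aS)-8a-methyl-3,4,8,8a-tetrahydronaphthalene-1,6(2H,7H)-dione] | C1C[C@@]2(C)C(=CC1=O)CCCC2=O | starting material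
2 | (8aS)-6,6-(ethylenedithio)-8a-methyl-3,4,6,7,8,8a-hexahydronaphthalen-1(2H)-one (C6 carbonyl as 1,3-dithiolane) | C1C[C@@]2(C)C(=CC13SCCS3)CCCC2=O | intermediate
3 | potassium (8aS)-6,6-(ethylenedithio)-8a-methyl-3,4,6,7,8,8a-hexahydronaphthalen-1-olate (potassium enolate) | C1C[C@@]2(C)C(=CC13SCCS3)CCC=C2[O-].[K+] | intermediate (not isolated)
4 | (8aS)-6,6-(ethylenedithio)-8a-methyl-3,4,6,7,8,8a-hexahydronaphthalen-1-yl trifluoromethanesulfonate | C1C[C@@]2(C)C(=CC13SCCS3)CCC=C2OS(=O)(=O)C(F)(F)F | intermediate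
5 | 4-methoxybenzyl (8aS)-6,6-(ethylenedithio)-8a-methyl-3,4,6,7,8,8a-hexahydronaphthalene-1-carboxylate | C1C[C@@]2(C)C(=CC13SCCS3)CCC=C2C(=O)OCc4ccc(OC)cc4 | intermediate
6 | 4-methoxybenzyl (1S,8aR)-6,6-(ethylenedithio)-8a-methyl-1,2,3,4,6,7,8,8a-octahydronaphthalene-1-carboxylate | C1C[C@@]2(C)C(=CC13SCCS3)CCC[C@@H]2C(=O)OCc4ccc(OC)cc4 | intermediate
7 | 4-methoxybenzyl (1S,8aR)-8a-methyl-6-oxo-1,2,3,4,6,7,8,8a-octahydronaphthalene-1-carboxylate | C1C[C@@]2(C)C(=CC1=O)CCC[C@@H]2C(=O)OCc3ccc(OC)cc3 | intermediate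
8 | lithium dienolate of 7 (O–C6=C7 with C4a=C5 kept; 1S,8aR) | [Li+].[O-]C1=CC[C@@]2(C)C(=C1)CCC[C@@H]2C(=O)OCc3ccc(OC)cc3 | intermediate (not isolated)
9 | 4-methoxybenzyl (1S,7R,8aR)-7-allyl-8a-methyl-6-oxo-1,2,3,4,6,7,8,8a-octahydronaphthalene-1-carboxylate | C=CC[C@@H]1C[C@@]2(C)C(=CC1=O)CCC[C@@H]2C(=O)OCc3ccc(OC)cc3 | intermediate
10 | 4-methoxybenzyl (1S,7R,8aR)-7-allyl-6-(tert-butyldimethylsilyloxy)-8a-methyl-1,2,3,7,8,8a-hexahydronaphthalene-1-carboxylate | C=CC[C@@H]1C[C@@]2(C)C(C=C1O[Si](C)(C)C(C)(C)C)=CCC[C@@H]2C(=O)OCc3ccc(OC)cc3 | intermediate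
11 | (R)-4-benzyloxazolidin-2-one | O=C1N[C@H](Cc2ccccc2)CO1 | starting material
12 | hexanoyl chloride | CCCCCC(Cl)=O | starting material
13 | (R)-4-benzyl-3-hexanoyloxazolidin-2-one | CCCCCC(=O)N1[C@H](Cc2ccccc2)COC1=O | intermediate
14 | sodium (Z)-enolate of 13 | CCCC/C=C(\[O-])N1[C@H](Cc2ccccc2)COC1=O.[Na+] | intermediate (not isolated)
15 | (R)-4-benzyl-3-[(R)-2-methylhexanoyl]oxazolidin-2-one | CCCC[C@@H](C)C(=O)N1[C@H](Cc2ccccc2)COC1=O | intermediate
16 | (R)-2-methylhexan-1-ol | CCCC[C@@H](C)CO | intermediate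
17 | (R)-2-methylhexanal | CCCC[C@@H](C)C=O | intermediate (not isolated)
18 | ethyl (2E,4R)-2,4-dimethyloct-2-enoate | CCCC[C@@H](C)/C=C(\C)C(=O)OCC | intermediate
19 | lithium (2E,4R)-2,4-dimethyloct-2-enoate | CCCC[C@@H](C)/C=C(\C)C(=O)[O-].[Li+] | intermediate (not isolated)
20 | (2E,4R)-2,4-dimethyloct-2-enoic acid | CCCC[C@@H](C)/C=C(\C)C(O)=O | intermediate
21 | bis[(2E,4R)-2,4-dimethyloct-2-enoyloxy](phenyl)-λ3-iodane | CCCC[C@@H](C)/C=C(\C)C(=O)OI(OC(=O)/C(C)=C/[C@H](C)CCCC)c1ccccc1 | intermediate (not isolated)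
22 | 4-methoxybenzyl (1S,4R,7R,8aR)-7-allyl-4-[(2E,4R)-2,4-dimethyloct-2-enoyloxy]-8a-methyl-6-oxo-1,2,3,4,6,7,8,8a-octahydronaphthalene-1-carboxylate | C=CC[C@@H]1C[C@@]2(C)C(=CC1=O)[C@H](OC(=O)/C(C)=C/[C@H](C)CCCC)CC[C@@H]2C(=O)OCc3ccc(OC)cc3 | intermediate
23 | (1S,4R,7R,8aR)-7-allyl-4-[(2E,4R)-2,4-dimethyloct-2-enoyloxy]-8a-methyl-6-oxo-1,2,3,4,6,7,8,8a-octahydronaphthalene-1-carboxylic acid | C=CC[C@@H]1C[C@@]2(C)C(=CC1=O)[C@H](OC(=O)/C(C)=C/[C@H](C)CCCC)CC[C@@H]2C(O)=O | intermediate
24 | (1S,4R,7S,8aR)-7-(2,3-dihydroxypropyl)-4-[(2E,4R)-2,4-dimethyloct-2-enoyloxy]-8a-methyl-6-oxo-1,2,3,4,6,7,8,8a-octahydronaphthalene-1-carboxylic acid (both carbinol epimers) | OCC(O)C[C@@H]1C[C@@]2(C)C(=CC1=O)[C@H](OC(=O)/C(C)=C/[C@H](C)CCCC)CC[C@@H]2C(O)=O | intermediate (not isolated)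
25 | (1S,4R,7S,8aR)-4-[(2E,4R)-2,4-dimethyloct-2-enoyloxy]-8a-methyl-6-oxo-7-(2-oxoethyl)-1,2,3,4,6,7,8,8a-octahydronaphthalene-1-carboxylic acid | O=CC[C@@H]1C[C@@]2(C)C(=CC1=O)[C@H](OC(=O)/C(C)=C/[C@H](C)CCCC)CC[C@@H]2C(O)=O | intermediate
26 | (1S,4R,7S,8aR)-4-[(2E,4R)-2,4-dimethyloct-2-enoyloxy]-8a-methyl-6-oxo-7-(3-oxoprop-1-en-2-yl)-1,2,3,4,6,7,8,8a-octahydronaphthalene-1-carboxylic acid (CNP0143497.3) | C=C(C=O)[C@@H]1C[C@@]2(C)C(=CC1=O)[C@H](OC(=O)/C(C)=C/[C@H](C)CCCC)CC[C@@H]2C(=O)O | target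

**Step count and risk**

Total step count: 16 (11 on the decalin line, 5 for the side-chain acid).
Longest linear sequence: 11 steps (steps 1–7 and 13–16, from 1 to 26).

Three steps most likely to fail:

Step 4 (CuH conjugate reduction that sets C1). The enoate is hindered at its α carbon and sits next to a dithiolane, so the reduction may be slow or the kinetic protonation may give some of the axial ester. The fallback sets out from 2 and comes back to the route at 6, replacing steps 2 to 4 by a one-carbon homologation with thermodynamic control of C1. Ph3P(CH2OMe)Cl and KOtBu in THF at 0 °C give (methoxymethylidene)triphenylphosphorane F1, which converts the C1 ketone of 2 by Wittig olefination into the enol ether (8aS)-6,6-(ethylenedithio)-1-(methoxymethylidene)-8a-methyl-1,2,3,4,6,7,8,8a-octahydronaphthalene F2. Hydrolysis with 2 M HCl in THF followed by K2CO3 in MeOH equilibrates the product to the equatorial aldehyde (1S,8aR)-6,6-(ethylenedithio)-8a-methyl-1,2,3,4,6,7,8,8a-octahydronaphthalene-1-carbaldehyde F3. Pinnick oxidation (NaClO2, NaH2PO4, excess 2-methylbut-2-ene, t-BuOH/H2O) gives (1S,8aR)-6,6-(ethylenedithio)-8a-methyl-1,2,3,4,6,7,8,8a-octahydronaphthalene-1-carboxylic acid F4, and alkylation with 4-MeOC6H4CH2Cl and Cs2CO3 in DMF gives 6.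

Step 13 (the proposed new γ-acyloxylation). The open questions are attack at C5 (α) instead of C4 (γ), formation of the 4α epimer, and over-oxidation to the linear dienone by loss of a C3 proton. The fallback uses known chemistry, sets out from 10 and comes back at 22. Vinylogous Rubottom oxidation of 10 with mCPBA (1.05 equiv, NaHCO3, CH2Cl2, −20 °C, aqueous work-up) gives the axial allylic alcohol 4-methoxybenzyl (1S,4R,7R,8aR)-7-allyl-4-hydroxy-8a-methyl-6-oxo-1,2,3,4,6,7,8,8a-octahydronaphthalene-1-carboxylate F5, following the known β-face preference of peracid attack on ring-fused dienol ethers. Acid 20 is activated with 2,4,6-Cl3C6H2COCl and Et3N in THF as the mixed anhydride (2E,4R)-2,4-dimethyloct-2-enoic 2,4,6-trichlorobenzoic anhydride F6, which acylates F5 with DMAP in PhMe at rt to 40 °C (Yamaguchi esterification) to give 22.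

Step 16 (α-methylenation to the acrolein). The product has a C7 hydrogen activated by both the ketone and the enal, so the amine catalyst may move the exocyclic alkene into conjugation with the ketone or add to the enal. The fallback sets out from 25 and comes back at 26, forming the alkene by a thermal syn elimination without base. Mannich reaction of 25 with Me2N=CH2+ I− in CH2Cl2 at rt gives the Mannich base (1S,4R,7S,8aR)-7-[3-(dimethylamino)-1-oxopropan-2-yl]-4-[(2E,4R)-2,4-dimethyloct-2-enoyloxy]-8a-methyl-6-oxo-1,2,3,4,6,7,8,8a-octahydronaphthalene-1-carboxylic acid F7. Oxidation with mCPBA (1.0 equiv, CH2Cl2, −20 °C) gives the corresponding amine N-oxide F8, which undergoes Cope elimination on warming to rt to give 26.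

**Further compounds**

F1 | step 4 | (methoxymethylidene)triphenylphosphorane | COC=P(c1ccccc1)(c1ccccc1)c1ccccc1
F2 | step 4 | (8aS)-6,6-(ethylenedithio)-1-(methoxymethylidene)-8a-methyl-1,2,3,4,6,7,8,8a-octahydronaphthalene (E/Z mixture) | C1C[C@@]2(C)C(=CC13SCCS3)CCCC2=COC
F3 | step 4 | (1S,8aR)-6,6-(ethylenedithio)-8a-methyl-1,2,3,4,6,7,8,8a-octahydronaphthalene-1-carbaldehyde | C1C[C@@]2(C)C(=CC13SCCS3)CCC[C@@H]2C=O
F4 | step 4 | (1S,8aR)-6,6-(ethylenedithio)-8a-methyl-1,2,3,4,6,7,8,8a-octahydronaphthalene-1-carboxylic acid | C1C[C@@]2(C)C(=CC13SCCS3)CCC[C@@H]2C(O)=O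
F5 | step 13 | 4-methoxybenzyl (1S,4R,7R,8aR)-7-allyl-4-hydroxy-8a-methyl-6-oxo-1,2,3,4,6,7,8,8a-octahydronaphthalene-1-carboxylate | C=CC[C@@H]1C[C@@]2(C)C(=CC1=O)[C@H](O)CC[C@@H]2C(=O)OCc3ccc(OC)cc3
F6 | step 13 | (2E,4R)-2,4-dimethyloct-2-enoic 2,4,6-trichlorobenzoic anhydride | CCCC[C@@H](C)/C=C(\C)C(=O)OC(=O)c1c(Cl)cc(Cl)cc1Cl
F7 | step 16 | (1S,4R,7S,8aR)-7-[3-(dimethylamino)-1-oxopropan-2-yl]-4-[(2E,4R)-2,4-dimethyloct-2-enoyloxy]-8a-methyl-6-oxo-1,2,3,4,6,7,8,8a-octahydronaphthalene-1-carboxylic acid (both side-chain epimers) | CN(C)CC(C=O)[C@@H]1C[C@@]2(C)C(=CC1=O)[C@H](OC(=O)/C(C)=C/[C@H](C)CCCC)CC[C@@H]2C(O)=O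
F8 | step 16 | N-oxide of F7 | C[N+](C)([O-])CC(C=O)[C@@H]1C[C@@]2(C)C(=CC1=O)[C@H](OC(=O)/C(C)=C/[C@H](C)CCCC)CC[C@@H]2C(O)=O
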